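**Retrosynthetic overview** (listed from the starting-material end, so the numbering runs forward)
- C–Br bonds at C3 and C5 of ring A: exhaustive electrophilic bromination of 4-bromo-2-fluorobenzaldehyde 1 (via 2 to 3); CHO, F and Br all direct to the same two positions.
- Diaryl ether, cut on the ring A side: 2-bromophenol 4 (ring B) displaces the CHO-activated fluoride of 3 to give 5. This reverses the usual polarity (O-arylation of a protected bromocatechol, then deprotection).
- Phenol OH: the same CHO is a latent hydroxyl, revealed by Dakin-type Baeyer–Villiger oxidation of 5 via formate 6 to target 7.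
- No ring is formed (both benzene rings are bought); no protecting group and no transition metal is used.

Assumption: the target has no stereocentre (it is achiral), so the SMILES defines it fully and no stereocontrol is needed.

**Route**

Step 1
Reactants: 1 4-bromo-2-fluorobenzaldehyde
Product: 3 3,4,5-tribromo-2-fluorobenzaldehyde, via 4,5-dibromo-2-fluorobenzaldehyde 2 (not isolated)
Conditions: dibromoisocyanuric acid (1.2 equiv), conc. H2SO4, 20 °C then 50 °C
Reagents that add atoms: dibromoisocyanuric acid, O=C1NC(=O)N(Br)C(=O)N1Br
Why: Electrophilic aromatic bromination with a superelectrophilic N-bromo reagent in H2SO4 (a system that brominates nitroarenes and nitrobenzaldehydes) works because the meta-directing protonated CHO, the ortho/para-directing F and the ortho-directing C4–Br all converge on C5 (first, para to F) and C3 (second), while C6 is ortho to CHO and meta to F; no stereocentre is formed.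

Step 2
Reactants: 3 3,4,5-tribromo-2-fluorobenzaldehyde; 4 2-bromophenol
Product: 5 3,4,5-tribromo-2-(2-bromophenoxy)benzaldehyde
Conditions: K2CO3 (1.5 equiv), DMF, 60 °C
Reagents that add atoms: none
Why: SNAr (addition–elimination) at C2, where the ortho-formyl group and the ortho/para bromines stabilise the Meisenheimer adduct and fluoride leaves far faster than the hindered para-bromide at C4 (element effect), so the ring A carbon–oxygen bond forms at one position only; no stereocentre is formed.

Step 3
Reactants: 5 3,4,5-tribromo-2-(2-bromophenoxy)benzaldehyde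
Product: 7 3,4,5-tribromo-2-(2-bromophenoxy)phenol, via aryl formate 6 (not isolated)
Conditions: mCPBA (1.5 equiv), CH2Cl2, 40 °C; then cat. HCl, MeOH, 20 °C
Reagents that add atoms: mCPBA (3-chloroperoxybenzoic acid), OOC(=O)c1cccc(Cl)c1
Why: Dakin-type Baeyer–Villiger oxidation, in which the peracid adds to the aldehyde and the aryl group, supported by the ortho-aryloxy oxygen, migrates to oxygen in the Criegee adduct to give the aryl formate, which acid-catalysed methanolysis cleaves to the phenol (the same oxidation is well established for halogenated 2-aryloxy aryl aldehydes and ketones); no stereocentre is formed.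

**Compound list**
1 | 4-bromo-2-fluorobenzaldehyde | O=Cc1ccc(Br)cc1F | starting material
2 | 4,5-dibromo-2-fluorobenzaldehyde | O=Cc1cc(Br)c(Br)cc1F | intermediate
3 | 3,4,5-tribromo-2-fluorobenzaldehyde | O=Cc1cc(Br)c(Br)c(Br)c1F | intermediate
4 | 2-bromophenol | Oc1ccccc1Br | starting material
5 | 3,4,5-tribromo-2-(2-bromophenoxy)benzaldehyde | O=Cc1cc(Br)c(Br)c(Br)c1Oc1ccccc1Br | intermediate
6 | 3,4,5-tribromo-2-(2-bromophenoxy)phenyl formate | O=COc1cc(Br)c(Br)c(Br)c1Oc1ccccc1Br | intermediate
7 | 3,4,5-tribromo-2-(2-bromophenoxy)phenol | Oc1cc(Br)c(Br)c(Br)c1Oc1ccccc1Br | target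

**Count**
Total step count: 3. Longest linear sequence: 3 steps (1 → 3 → 5 → 7).

**Steps most likely to fail, with fallbacks**

Step 1 (the second bromination, at C3 of a ring that already carries CHO, F and two Br, may stall at 2 or the aldehyde may be oxidised). The fallback sets out from 2, isolated after a mild first bromination with 0.55 equiv of dibromoisocyanuric acid at 20 °C, and comes back at 3. It replaces electrophilic substitution by directed deprotonation. MeOH, HC(OMe)3 and cat. TsOH convert 2 into 4,5-dibromo-2-fluorobenzaldehyde dimethyl acetal F1. TMPMgCl·LiCl, i.e. (2,2,6,6-tetramethylpiperidin-1-yl)magnesium chloride·LiCl, in THF at −30 °C removes C3–H, the only proton flanked by F and Br, to give [2,3-dibromo-5-(dimethoxymethyl)-6-fluorophenyl]magnesium chloride F2 (LiCl complex, not isolated). BrCCl2CCl2Br then brominates the carbanion to give 3,4,5-tribromo-2-fluorobenzaldehyde dimethyl acetal F3, and aq. HCl in THF unmasks 3.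

Step 3 (ring A is electron-poor and its aryloxy group is twisted by two ortho neighbours, so hydride migration to the benzoic acid may compete with aryl migration). The fallback sets out from 5 and comes back at 7. It swaps the aldehyde for a methyl ketone, where only aryl migration is productive. MeMgBr (THF, −78 °C) adds to 5 to give racemic 1-[3,4,5-tribromo-2-(2-bromophenoxy)phenyl]ethanol F4. Dess–Martin periodinane (CH2Cl2, 20 °C) oxidises it to 1-[3,4,5-tribromo-2-(2-bromophenoxy)phenyl]ethanone F5. CF3CO3H (from (CF3CO)2O and urea·H2O2, Na2HPO4, CH2Cl2, 0 to 20 °C) effects Baeyer–Villiger oxidation to 3,4,5-tribromo-2-(2-bromophenoxy)phenyl acetate F6, since aryl migrates far better than methyl. Cat. K2CO3 in MeOH cleaves F6 to 7.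

Step 2 (the fluoride sits between CHO and Br and the nucleophile is itself ortho-substituted, so the substitution may be sluggish). The fallback sets out from 3 and comes back at 5. It reverses the polarity of the ether formation. Acetohydroxamic acid and K2CO3 in DMSO at 80 °C act as a small hydroxide surrogate: SNAr gives N-(2,3,4-tribromo-6-formylphenoxy)acetamide F7 (not isolated), which fragments in the flask by a Lossen-type rearrangement to 3,4,5-tribromo-2-hydroxybenzaldehyde F8. Separately, 1-bromo-2-iodobenzene is oxidised with mCPBA and TsOH·H2O to 1-bromo-2-[hydroxy(tosyloxy)iodo]benzene F9 (not isolated), which is treated with 1,3,5-trimethoxybenzene to give (2-bromophenyl)(2,4,6-trimethoxyphenyl)iodonium tosylate F10. F8, K2CO3 and F10 in MeCN at 70 °C then give 5 by metal-free ligand coupling at trivalent iodine, which transfers the less electron-rich 2-bromophenyl group to oxygen.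

**Further compounds**
F1 | step 1 | 4,5-dibromo-2-fluorobenzaldehyde dimethyl acetal | COC(OC)c1cc(Br)c(Br)cc1F
F2 | step 1 | [2,3-dibromo-5-(dimethoxymethyl)-6-fluorophenyl]magnesium chloride | COC(OC)c1cc(Br)c(Br)c([Mg]Cl)c1F
F3 | step 1 | 3,4,5-tribromo-2-fluorobenzaldehyde dimethyl acetal | COC(OC)c1cc(Br)c(Br)c(Br)c1F
F4 | step 3 | racemic 1-[3,4,5-tribromo-2-(2-bromophenoxy)phenyl]ethanol | CC(O)c1cc(Br)c(Br)c(Br)c1Oc1ccccc1Br
F5 | step 3 | 1-[3,4,5-tribromo-2-(2-bromophenoxy)phenyl]ethanone | CC(=O)c1cc(Br)c(Br)c(Br)c1Oc1ccccc1Br
F6 | step 3 | 3,4,5-tribromo-2-(2-bromophenoxy)phenyl acetate | CC(=O)Oc1cc(Br)c(Br)c(Br)c1Oc1ccccc1Br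
F7 | step 2 | N-(2,3,4-tribromo-6-formylphenoxy)acetamide | CC(=O)NOc1c(C=O)cc(Br)c(Br)c1Br
F8 | step 2 | 3,4,5-tribromo-2-hydroxybenzaldehyde | O=Cc1cc(Br)c(Br)c(Br)c1O
F9 | step 2 | 1-bromo-2-[hydroxy(tosyloxy)iodo]benzene | Cc1ccc(cc1)S(=O)(=O)OI(O)c1ccccc1Br
F10 | step 2 | (2-bromophenyl)(2,4,6-trimethoxyphenyl)iodonium tosylate | COc1cc(OC)c([I+]c2ccccc2Br)c(OC)c1.Cc1ccc(cc1)S([O-])(=O)=O
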